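## Analysis of the target

Compound 25 is a depsidone with a fused hydroxy-lactone. The locants of the isobenzofuro[4,5-b][1,4]benzodioxepine skeleton are used: ring A is C7a–C8–C9–C10–C11–C11a and ring B is C3a–C4–C5–C5a–C12a–C12b. The seven-membered ring C holds the diaryl ether oxygen O12 and the aryl ester C7(=O)–O6, and the five-membered ring D (C1, O2, C3) is a 3-hydroxyphthalide fused at C3a–C12b.

Ring A carries methyl (C8), hydrogen (C9), methoxy (C10) and hydroxyl (C11). Ring B has no hydrogen and carries, in order, the lactone carbonyl carbon (on C3a), hydroxyl (C4), methyl (C5), the ester oxygen (C5a), the ether oxygen (C12a) and the lactol carbon (on C12b).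

The only stereocentre is C1 (R), the hemiacetal carbon of a masked 2-formylbenzoic acid. It has no neighbouring stereocentre and can epimerize by ring-chain tautomerism, so it must be set last and released under neutral conditions.

The sensitive groups are this lactol, the aryl ester of ring C (opened by hydroxide, alkoxides and amines) and two free phenols. Together they rule out basic or oxidizing conditions late in the route.

The synthesis is hard because ring B is hexasubstituted, with three contiguous oxygens in different roles and two adjacent carbon substituents of different oxidation level. In addition, the ether oxygen joins two carbons that each have two ortho substituents, a poor case for Ullmann or SNAr coupling.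

The strategy reads ring B as a folded polyketide. From C3a round to C5a the substituents follow the pattern of a 3-methylresorcylate (carboxyl, O, methyl, O), and C12b, next to the carboxyl-bearing carbon, carries a carbon at the aldehyde level. That is what an aldol condensation between the α-carbon of a masked β-keto acid and a ketone six atoms away leaves behind. In such a chain C12a lies between two ketones, so the ring A oxygen can be attached to it as an ordinary alkyl aryl ether before ring B exists.

## Retrosynthetic reasoning

**25 ⇒ 24 ⇒ 23.** The C1 hydroxyl is traced back to the (R)-acetate 24 and this to the racemic lactol 23. Cutting the acetyl–oxygen bond, not a bond at C1, means the release of 25 does not touch the stereocentre. Because 23 racemizes through its ring-opened form, an enantioselective acyl transfer can in principle convert all of it to 24. The forward steps are an acylation that selects one lactol enantiomer while the other equilibrates, then a deacylation at the acyl carbon under neutral conditions.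

**23 ⇒ 21.** The lactol ring and the C4 phenol are masked together: C1 as a dimethyl acetal, and the C3 carboxyl with the C4 oxygen as an acetonide (a benzodioxinone). These are the forms in which the key step delivers those carbons. One aqueous acid treatment has to open both without cleaving the ring C ester.

**21 ⇒ 20 ⇒ 18.** Ring C is opened at the ester bond C7–O6 and not at the ether O12. The ester closes by intramolecular acylation of a phenol already held ortho to the ether, whereas the ether would need a coupling between two hindered arenes. In 18 the ring A carboxyl is free and the C11 oxygen is a benzyl ether, so the C5a hydroxyl is the only free hydroxyl when the lactone is closed. The benzyl group is then removed by hydrogenolysis (20 ⇒ 21), before the reducible lactol exists.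

**18 ⇒ 16 (key disconnection).** Ring B is cut at C3a–C12b and read back as an aldol condensation. This gives the open-chain diketo-dioxinone 16, in which C3a is C5 of a 1,3-dioxin-4-one, C5 is a methine carrying the methyl group, C5a and C12b are ketones, C12a is the aryloxy-bearing carbon between them, and C1 is a dimethoxymethyl group. The gain is that all six substituents of ring B are fixed by the order of the chain and no substitution on a finished arene is needed. The forward reaction must make the dioxinone carbon attack the acetal-flanked ketone and then lose water.

**16 ⇒ 13 + 14.** The bond C12a–C12b is cut as a Claisen condensation between the aryloxy-bearing carbon of keto-dioxinone 13 and the ester 14. The carbanion needed sits ortho to the ring A carboxyl. If that carboxyl were an ester, the carbanion would close onto it in a Dieckmann reaction to a 3-hydroxybenzofuran. The ring A carboxyl is therefore carried as the free acid, which is a non-electrophilic lithium carboxylate under the basic conditions. This also saves an esterification and a deprotection.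

**13 ⇒ 10 + 7, and 10 ⇒ 8.** The bond between the methine and the C5a ketone is cut as acylation of the dienolate of 10 by the Weinreb amide 7. The amide keeps the adduct tetrahedral until work-up, so the acidic product never meets the dienolate. The C5 methyl is put on at the outset by γ-methylation of dioxinone 8, where only one position can react.

**7 ⇒ 6 ⇒ 4 + 5, and 4 ⇒ 3 ⇒ 2 ⇒ 1.** The O12–CH2 bond is cut as a Williamson alkylation of the salicylaldehyde hydroxyl of 4 with the chloroacetamide 5, and the ring A carboxyl comes from the aldehyde by oxidation. The oxygen pattern of ring A is taken from 1, whose two free positions are equivalent. Formylation gives 2, and the formyl group then directs cleavage of the two nearest methyl ethers (3). The two phenols of 3 differ enough (one conjugated with and chelated to the formyl group, one not) to be benzylated selectively (4).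

## Alternatives that were turned down

**Alternative 1:** The diaryl ether bond C11a–O12 is traced back to an aryl ester. In the eight-membered lactone A1, ring A is tied to ring B by a benzylic ether (the later C7 as a CH2 group) and by an ester from a ring A carboxyl on C11a to the later ether oxygen. The forward key step uses the zerovalent nickel complex Ni(cod)2 with 1,2-bis(dicyclohexylphosphino)ethane: insertion into the acyl–oxygen bond, decarbonylation and C–O reductive elimination contract the ring to the dibenzodioxepine A2.

- In its favour: both arenes are made separately by ordinary aromatic chemistry and joined by two easy bonds, and the crowded diaryl ether forms intramolecularly.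
- Against it: decarbonylative etherification is secure for esters of electron-poor aromatic acids, whereas here the acyl carbon sits on an electron-rich, doubly ortho-substituted ring. Decarbonylation inside a medium-ring acylnickel species and reductive elimination of a diaryl ether with four ortho substituents are both demanding. A2 then still needs oxidation of the C7 methylene to the lactone carbonyl in competition with two aryl methyl groups, selective removal of two isopropyl ethers beside a methyl ether, and a prior stepwise construction of hexasubstituted ring B.
- Comparison: it is more convergent, and the chemistry of rings A and B is independent. The chosen route offers instead a ring B whose substitution pattern follows from the chain, C7 already at the acid level, and an ether oxygen attached by SN2 at a CH2 group.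

**Alternative 2:** The ester bond C5a–O6 is traced back to a C–H bond. The precursor A3 is a diaryl ether with the ring A carboxylic acid and a ring B phenol (C4) para to the ether oxygen. In the forward key step the trivalent iodine oxidant PhI(OAc)2 dearomatizes that phenol and the acid adds at C12a to give the spiro ketal lactone A4. BF3·OEt2 then has to move the acyloxy oxygen to C5a, and rearomatization gives the depsidone A5.

- In its favour: ring B needs one oxygen fewer, the sequence is late and convergent, and A5 is close to the target.
- Against it: A3 still requires a coupling of two crowded arenes for the diaryl ether. Its phenol is a chelated salicylate that also carries a formyl group, an electron-poor substrate for iodine oxidation. In A4 the acyloxy shift must outrun aryloxy migration and hydrolysis of the mixed ketal, which would cut ring A off; the shift itself has no secure precedent. The final ester cleavage on ring B must spare the ring C ester.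
- Comparison: on paper it has fewer steps after the coupling, which is a real advantage. The chosen route avoids any change of oxidation state on a finished arene, and it avoids the aryl–oxygen coupling altogether.

**Alternative 3:** Ring A is cut at C7a–C11a and C8–C9. The precursor A6 is a ring B aryl but-2-ynoate (ester on O6) carrying on O12 a 2-silyloxy-3-methoxycyclohexa-1,3-diene. In the forward key step, heating brings about an intramolecular [4+2] addition, and the bicyclo[2.2.2]octadiene then loses its two-carbon bridge in a retro-[4+2] step (Alder–Rickert), giving A7 with rings A, B and C complete.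

- In its favour: rings A and C form in one operation with regiochemistry fixed by the tether, there is no lactonization, no coupling of hindered arenes, and aromatization drives the step.
- Against it: a diene with three contiguous enol-type oxygens (aryl, silyl, methyl) is hard to prepare as one regioisomer and is labile to hydrolysis. The aryl ester in the tether prefers the conformation that holds the alkyne away from the diene. The temperature needed for bridge loss threatens the tert-butyl ester and the acetal. Hexasubstituted ring B, with two adjacent oxygens that must be differentiated, is left entirely to other chemistry.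
- Comparison: for rings A and C it is stronger than the chosen route, which needs a separate lactonization. The chosen route spends its key step on ring B, the ring no simple aromatic starting material provides, and takes ring A from 1 by known selective operations.

Key step: step 9

Remark on the chemistry: C1 is a hemiacetal carbon, and it is assumed that its ring-chain tautomerism (and so its racemization) is slow without acid or base, so that the (R)-lactol released under neutral conditions in the last step can be isolated without erosion.

## Route

Step 1
Reactants: 1 3,4,5-trimethoxytoluene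
Product: 2 2,3,4-trimethoxy-6-methylbenzaldehyde
Conditions: POCl3, DMF, 0 to 70 °C; aq. NaOAc
Reagents that add atoms: N,N-dimethylformamide, CN(C)C=O (formyl carbon); water, O (formyl oxygen)
Why: Vilsmeier–Haack formylation; the two free ring positions are equivalent and each is activated by an ortho and a para methoxy group, so a single aldehyde should result.

Step 2
Reactants: 2 2,3,4-trimethoxy-6-methylbenzaldehyde
Product: 3 2,3-dihydroxy-4-methoxy-6-methylbenzaldehyde
Conditions: BCl3 (2.5 equiv), CH2Cl2, −10 °C to rt; H2O
Reagents that add atoms: none
Why: Chelation-directed ether cleavage: boron bound to the formyl oxygen cleaves the ortho methyl ether, the resulting aryloxyborane reaches the next methoxy group through a five-membered chelate, and the methoxy group para to the formyl group is out of reach.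

Step 3
Reactants: 3 2,3-dihydroxy-4-methoxy-6-methylbenzaldehyde
Product: 4 3-(benzyloxy)-2-hydroxy-4-methoxy-6-methylbenzaldehyde
Conditions: NaH (2.2 equiv), DMSO, rt; BnBr (1.0 equiv)
Reagents that add atoms: benzyl bromide, BrCc1ccccc1
Why: Williamson alkylation of the catechol dianion; the C2 oxide is delocalized into the formyl group and chelated to it, so the localized C3 oxide should be the more nucleophilic site.

Step 4
Reactants: 4 3-(benzyloxy)-2-hydroxy-4-methoxy-6-methylbenzaldehyde; 5 2-chloro-N-methoxy-N-methylacetamide
Product: 6 2-[2-(benzyloxy)-6-formyl-3-methoxy-5-methylphenoxy]-N-methoxy-N-methylacetamide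
Conditions: K2CO3, KI (0.2 equiv), DMF, 50 °C
Reagents that add atoms: none
Why: Williamson ether synthesis with Finkelstein activation of the chloride; the amide α-protons are too weakly acidic under carbonate for a Rap–Stoermer-type condensation onto the neighbouring aldehyde.

Step 5
Reactants: 6 2-[2-(benzyloxy)-6-formyl-3-methoxy-5-methylphenoxy]-N-methoxy-N-methylacetamide
Product: 7 3-(benzyloxy)-4-methoxy-2-{2-[methoxy(methyl)amino]-2-oxoethoxy}-6-methylbenzoic acid
Conditions: NaClO2, NaH2PO4, 2-methyl-2-butene, t-BuOH/H2O, rt
Reagents that add atoms: sodium chlorite, [Na+].[O-]Cl=O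
Why: Pinnick oxidation of the aryl aldehyde; the alkene scavenger removes hypochlorous acid, so the electron-rich ring, the benzyl ether and the Weinreb amide should stay untouched.

Step 6
Reactants: 8 2,2,6-trimethyl-4H-1,3-dioxin-4-one
Product: 10 6-ethyl-2,2-dimethyl-4H-1,3-dioxin-4-one, via lithium dienolate 9 (not isolated)
Conditions: LiN(i-Pr)2 (1.1 equiv), THF, −78 °C; MeI, DMPU, −78 to −40 °C
Reagents that add atoms: iodomethane, CI
Why: γ-Alkylation of a dioxinone dienolate; deprotonation at the C6 methyl group gives the extended enolate 9, which should react with the small electrophile at its terminal carbon.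

Step 7
Reactants: 10 6-ethyl-2,2-dimethyl-4H-1,3-dioxin-4-one; 7 3-(benzyloxy)-4-methoxy-2-{2-[methoxy(methyl)amino]-2-oxoethoxy}-6-methylbenzoic acid
Product: 13 3-(benzyloxy)-2-[3-(2,2-dimethyl-4-oxo-4H-1,3-dioxin-6-yl)-2-oxobutoxy]-4-methoxy-6-methylbenzoic acid (racemic), via lithium dienolate 11 (not isolated), via lithium carboxylate 12 (not isolated)
Conditions: 7, LiN(SiMe3)2 (1.0 equiv), THF, −78 °C; added to 10 (1.5 equiv), LiN(i-Pr)2 (1.5 equiv), THF, −78 °C; −78 to −30 °C; cold 1 M HCl
Reagents that add atoms: none
Why: Weinreb ketone synthesis with a dioxinone dienolate: the γ-carbon of 11 adds to the amide of 12 and the chelated tetrahedral adduct holds until the acid quench, so the acidic product never meets the dienolate; the carboxylate is not electrophilic and the amide α-protons are too weakly acidic to quench 11.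

Step 8
Reactants: 13 3-(benzyloxy)-2-[3-(2,2-dimethyl-4-oxo-4H-1,3-dioxin-6-yl)-2-oxobutoxy]-4-methoxy-6-methylbenzoic acid; 14 methyl dimethoxyacetate
Product: 16 3-(benzyloxy)-2-{[5-(2,2-dimethyl-4-oxo-4H-1,3-dioxin-6-yl)-1,1-dimethoxy-2,4-dioxohexan-3-yl]oxy}-4-methoxy-6-methylbenzoic acid (mixture of keto-enol tautomers and diastereomers; used crude), via trilithium salt 15 (not isolated)
Conditions: LiN(i-Pr)2 (4.2 equiv), THF, −78 to −40 °C; 14 (2 equiv), −78 °C; AcOH, −78 °C; pH 5 buffer
Reagents that add atoms: none
Why: Crossed Claisen condensation of a 1,3-dicarbonyl polyanion: the last-formed and most basic carbanion, on the aryloxy-bearing carbon, attacks the poorly enolizable, inductively activated ester 14; the ring A carboxyl is a lithium carboxylate, which removes the ortho ester onto which this carbanion would otherwise close (Dieckmann) to a 3-hydroxybenzofuran; the fourth equivalent of base takes up the acidic proton of the diketone as it forms.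

Step 9
Reactants: 16 3-(benzyloxy)-2-{[5-(2,2-dimethyl-4-oxo-4H-1,3-dioxin-6-yl)-1,1-dimethoxy-2,4-dioxohexan-3-yl]oxy}-4-methoxy-6-methylbenzoic acid
Product: 18 3-(benzyloxy)-2-{[5-(dimethoxymethyl)-7-hydroxy-2,2,8-trimethyl-4-oxo-4H-1,3-benzodioxin-6-yl]oxy}-4-methoxy-6-methylbenzoic acid, via aldol adduct 17 (not isolated)
Conditions: Et3N (5 equiv), CH2Cl2, 4 Å MS, rt; pH 4 citrate buffer
Reagents that add atoms: none
Why: Et3N deprotonates 16 reversibly (the ring A acid rides along as its ammonium carboxylate); the productive anion is the dienolate formed by removing the methine proton between dioxinone C6 and the inner ketone, which makes dioxinone C5 nucleophilic. The hydrogen-bonded enol of the 1,3-diketone folds the chain so that C5 lies over the dimethoxyacetyl carbonyl, the most electrophilic ketone because of its two α-oxygens, and intramolecular aldol addition gives carbinol 17. Ring B closes in the 6-(enolendo)-exo-trig mode; E1cB loss of water and enolization of the remaining ketone then give the arene, and the gain of aromaticity makes the sequence irreversible. The closest known reaction type is the amine-mediated aromatization of 6-(2,4-dioxoalkyl)-1,3-dioxin-4-ones to acetonide-protected resorcylates. No stereocentre is created, since the three sp3 centres of 17 all become sp2. The selectivity needed is closure through carbon and not through the enol oxygen, which would add to C6 and give a 4-pyranone; it is secured by aprotic amine conditions at room temperature, under which the dioxinone does not open to an acylketene, and by C5 being the only carbon nucleophile that reaches a ketone through a six-membered ring. The aryloxy group cannot be expelled, because both neighbours of its carbon are carbonyl-derived carbons and no carbanion can form β to it; it ends on an sp2 ring carbon.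

Step 10
Reactants: 18 3-(benzyloxy)-2-{[5-(dimethoxymethyl)-7-hydroxy-2,2,8-trimethyl-4-oxo-4H-1,3-benzodioxin-6-yl]oxy}-4-methoxy-6-methylbenzoic acid
Product: 20 benzyl-protected depsidone acetonide (seven-membered lactone of 18; structure in the list), via O-acylisourea 19 (not isolated)
Conditions: DCC (1.3 equiv), DMAP (0.1 equiv), CH2Cl2 (0.005 M), 0 °C to rt
Reagents that add atoms: none
Why: Carbodiimide (Steglich-type) lactonization; the C5a hydroxyl is the only free hydroxyl and is held ortho to the ether oxygen, so acyl transfer from 19 should close the seven-membered ring C, with high dilution suppressing intermolecular esters.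

Step 11
Reactants: 20 benzyl-protected depsidone acetonide
Product: 21 depsidone acetonide with free C11 phenol (structure in the list)
Conditions: H2 (1 atm), Pd/C (10%), EtOAc, rt
Reagents that add atoms: none
Why: Hydrogenolysis of the aryl benzyl ether on palladium in a neutral solvent; the aryl ester, the acetonide and the dimethyl acetal are not reducible under these conditions, and the step precedes the lactol, which could be over-reduced.

Step 12
Reactants: 21 depsidone acetonide with free C11 phenol
Product: 23 racemic 1,4,11-trihydroxy-10-methoxy-5,8-dimethyl-1H-isobenzofuro[4,5-b][1,4]benzodioxepine-3,7-dione, via aldehyde 22 (not isolated)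
Conditions: TFA/H2O (9:1), 0 °C to rt
Reagents that add atoms: water, O
Why: Acid hydrolysis of the acetal gives aldehyde 22, whose hydrate attacks the neighbouring dioxinone carbonyl (5-exo-trig acyl transfer) and expels the C4 phenol as its acetone hemiketal, so the hydroxyphthalide forms directly; the diaryl lactone of ring C should survive aqueous acid at room temperature, and C1 forms racemic.

Step 13
Reactants: 23 racemic 1,4,11-trihydroxy-10-methoxy-5,8-dimethyl-1H-isobenzofuro[4,5-b][1,4]benzodioxepine-3,7-dione
Product: 24 (1R)-4,11-dihydroxy-10-methoxy-5,8-dimethyl-3,7-dioxo-1,3-dihydro-7H-isobenzofuro[4,5-b][1,4]benzodioxepin-1-yl acetate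
Conditions: immobilized Burkholderia cepacia lipase, vinyl acetate (5 equiv), Et3N (0.2 equiv), 2-MeTHF/toluene, 40 °C
Reagents that add atoms: vinyl acetate, C=COC(C)=O
Why: Lipase-catalysed acylative dynamic kinetic resolution of a lactol, a known reaction type for γ-hydroxy lactones of this kind; the chiral acyl-enzyme should acetylate the (R)-lactol faster (the empirical size rule for lipases, with the arene as the large group, points to R) while the (S)-lactol equilibrates through the ring-opened formyl carboxylate, which the amine promotes; any phenol acetate formed on the side is removed in step 14.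

Step 14
Reactants: 24 (1R)-4,11-dihydroxy-10-methoxy-5,8-dimethyl-3,7-dioxo-1,3-dihydro-7H-isobenzofuro[4,5-b][1,4]benzodioxepin-1-yl acetate
Product: 25 (1R)-1,4,11-trihydroxy-10-methoxy-5,8-dimethyl-1H-isobenzofuro[4,5-b][1,4]benzodioxepine-3,7-dione
Conditions: immobilized Burkholderia cepacia lipase, n-BuOH (5 equiv), MTBE/2-MeTHF, 20 °C, no base; filtration, evaporation below 25 °C, crystallization
Reagents that add atoms: none
Why: Enzymatic alcoholysis of the activated acetate; the serine attacks the acetyl carbon, so the C1–O bond is never broken and the configuration set in step 13 is kept, and the neutral aprotic medium avoids the acid or base that would open the lactol.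

## Compound list

1 | 3,4,5-trimethoxytoluene | COc1cc(C)cc(OC)c1OC | starting material
2 | 2,3,4-trimethoxy-6-methylbenzaldehyde | COc1cc(C)c(C=O)c(OC)c1OC | intermediate
3 | 2,3-dihydroxy-4-methoxy-6-methylbenzaldehyde | COc1cc(C)c(C=O)c(O)c1O | intermediate
4 | 3-(benzyloxy)-2-hydroxy-4-methoxy-6-methylbenzaldehyde | COc1cc(C)c(C=O)c(O)c1OCc1ccccc1 | intermediate
5 | 2-chloro-N-methoxy-N-methylacetamide | ClCC(=O)N(C)OC | starting material
6 | 2-[2-(benzyloxy)-6-formyl-3-methoxy-5-methylphenoxy]-N-methoxy-N-methylacetamide | COc1cc(C)c(C=O)c(OCC(=O)N(C)OC)c1OCc1ccccc1 | intermediate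
7 | 3-(benzyloxy)-4-methoxy-2-{2-[methoxy(methyl)amino]-2-oxoethoxy}-6-methylbenzoic acid | COc1cc(C)c(C(=O)O)c(OCC(=O)N(C)OC)c1OCc1ccccc1 | intermediate
8 | 2,2,6-trimethyl-4H-1,3-dioxin-4-one | CC1=CC(=O)OC(C)(C)O1 | starting material
9 | lithium 2,2-dimethyl-6-methylidene-6H-1,3-dioxin-4-olate (dienolate of 8) | [Li+].C=C1C=C([O-])OC(C)(C)O1 | intermediate (not isolated)
10 | 6-ethyl-2,2-dimethyl-4H-1,3-dioxin-4-one | CCC1=CC(=O)OC(C)(C)O1 | intermediate
11 | lithium 6-ethylidene-2,2-dimethyl-6H-1,3-dioxin-4-olate (dienolate of 10) | [Li+].CC=C1C=C([O-])OC(C)(C)O1 | intermediate (not isolated)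
12 | lithium carboxylate of 7 | [Li+].COc1cc(C)c(C(=O)[O-])c(OCC(=O)N(C)OC)c1OCc1ccccc1 | intermediate (not isolated)
13 | 3-(benzyloxy)-2-[3-(2,2-dimethyl-4-oxo-4H-1,3-dioxin-6-yl)-2-oxobutoxy]-4-methoxy-6-methylbenzoic acid, racemic | COc1cc(C)c(C(=O)O)c(OCC(=O)C(C)C2=CC(=O)OC(C)(C)O2)c1OCc1ccccc1 | intermediate
14 | methyl dimethoxyacetate | COC(OC)C(=O)OC | starting material
15 | trilithium salt of 13 (carboxylate, dioxinone dienolate and aryloxy enolate) | [Li+].[Li+].[Li+].COc1cc(C)c(C(=O)[O-])c(OC=C([O-])C(C)=C2C=C([O-])OC(C)(C)O2)c1OCc1ccccc1 | intermediate (not isolated)
16 | 3-(benzyloxy)-2-{[5-(2,2-dimethyl-4-oxo-4H-1,3-dioxin-6-yl)-1,1-dimethoxy-2,4-dioxohexan-3-yl]oxy}-4-methoxy-6-methylbenzoic acid, mixture of tautomers and diastereomers | COc1cc(C)c(C(=O)O)c(OC(C(=O)C(OC)OC)C(=O)C(C)C2=CC(=O)OC(C)(C)O2)c1OCc1ccccc1 | intermediate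
17 | aldol adduct: cyclohexenone carbinol fused to the dioxinone, carrying aryloxy, hydroxyl and dimethoxymethyl groups, stereoisomer mixture | COc1cc(C)c(C(=O)O)c(OC2C(=O)C(C)=C3OC(C)(C)OC(=O)C3C2(O)C(OC)OC)c1OCc1ccccc1 | intermediate (not isolated)
18 | 3-(benzyloxy)-2-{[5-(dimethoxymethyl)-7-hydroxy-2,2,8-trimethyl-4-oxo-4H-1,3-benzodioxin-6-yl]oxy}-4-methoxy-6-methylbenzoic acid | COc1cc(C)c(C(=O)O)c(Oc2c(O)c(C)c3OC(C)(C)OC(=O)c3c2C(OC)OC)c1OCc1ccccc1 | intermediate
19 | O-acylisourea of 18 with dicyclohexylcarbodiimide | COc1cc(C)c(C(=O)OC(=NC2CCCCC2)NC2CCCCC2)c(Oc2c(O)c(C)c3OC(C)(C)OC(=O)c3c2C(OC)OC)c1OCc1ccccc1 | intermediate (not isolated)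
20 | benzyl-protected depsidone acetonide: ring A (8-methyl, 10-methoxy, 11-benzyloxy) joined to ring B by O12 and the C7 ester; ring B carries the 5-methyl, the 2,2-dimethyl-1,3-dioxin-4-one across C3a/C4 and the dimethoxymethyl group on C12b | COc1cc(C)c2c(c1OCc1ccccc1)Oc1c(c(C)c3OC(C)(C)OC(=O)c3c1C(OC)OC)OC2=O | intermediate
21 | depsidone acetonide with free C11 phenol (20 without the benzyl group) | COc1cc(C)c2c(c1O)Oc1c(c(C)c3OC(C)(C)OC(=O)c3c1C(OC)OC)OC2=O | intermediate
22 | aldehyde: 21 with the dimethoxymethyl group hydrolysed to formyl | COc1cc(C)c2c(c1O)Oc1c(c(C)c3OC(C)(C)OC(=O)c3c1C=O)OC2=O | intermediate (not isolated)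
23 | racemic 1,4,11-trihydroxy-10-methoxy-5,8-dimethyl-1H-isobenzofuro[4,5-b][1,4]benzodioxepine-3,7-dione | COc1cc(C)c2c(c1O)Oc1c(c(C)c(O)c3c1C(O)OC3=O)OC2=O | intermediate
24 | (1R)-4,11-dihydroxy-10-methoxy-5,8-dimethyl-3,7-dioxo-1,3-dihydro-7H-isobenzofuro[4,5-b][1,4]benzodioxepin-1-yl acetate | COc1cc(C)c2c(c1O)Oc1c(c(C)c(O)c3c1[C@H](OC(C)=O)OC3=O)OC2=O | intermediate
25 | (1R)-1,4,11-trihydroxy-10-methoxy-5,8-dimethyl-1H-isobenzofuro[4,5-b][1,4]benzodioxepine-3,7-dione | COc1cc(C)c2c(c1O)Oc1c(c(C)c(O)c3c1[C@H](O)OC3=O)OC2=O | target

## Step count and risks

Total step count: 14. Longest linear sequence: 13 steps (steps 1 to 5, then 7 to 14); step 6 prepares the second fragment.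

**Step 9 (key step).** The most likely failure is closure through the enol oxygen onto dioxinone C6 (pyranone formation), or stalling before dehydration. The cause would be that both carbons flanking the inner ketone are substituted, which slows the folding of the chain and the attack of C5.

Fallback, from 16 and rejoining at 23: the dioxinone is opened thermally in toluene at 110 °C with tert-butanol. Loss of acetone gives the acylketene F1, which tert-butanol traps as the triketo tert-butyl ester F2. Its free β-keto ester methylene is a stronger carbon nucleophile than dioxinone C5, and aldol aromatization (a trace of Et3N, or silica) should give the tert-butyl resorcylate F3. DCC lactonization then gives the depsidone tert-butyl ester F4; the hydroxyl ortho to the ether oxygen closes the seven-membered ring, while the chelated salicylate hydroxyl could only form a nine-membered one. Hydrogenolysis (H2, Pd/C) gives the phenol F5. TFA/H2O removes the tert-butyl ester and the acetal together, and the formyl acid closes to 23.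

**Step 8.** The most likely failure is incomplete third deprotonation and aggregation of the lithium polyanion, together with proton transfer from the newly formed, more acidic diketone to unreacted polyanion, so that conversion stops early.

Fallback, from 10 and 4 and rejoining at 18: the C12a–O12 bond is formed last, under neutral conditions.
- Dienolate 11 is acylated with N-methoxy-N-methylacetamide to the methyl ketone 2,2-dimethyl-6-(3-oxobutan-2-yl)-4H-1,3-dioxin-4-one F6.
- Double deprotonation with LiN(i-Pr)2 and acylation with 14 give the diketo-dioxinone F7.
- Diazo transfer (4-acetamidobenzenesulfonyl azide, Et3N 1 equiv, MeCN, 0 °C, short contact so that aromatization does not intervene) gives the 2-diazo-1,3-diketone F8.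
- In parallel, 4 is oxidized (NaClO2, NaH2PO4, 2-methyl-2-butene) to 3-(benzyloxy)-2-hydroxy-4-methoxy-6-methylbenzoic acid F9 and esterified (allyl bromide, KHCO3, DMF) to the allyl ester F10.
- Rh2(OAc)4-catalysed O–H insertion of the carbenoid from F8 into the phenol of F10 gives F11, the allyl ester of 16. An ester is harmless here because no carbanion is ever generated next to it.
- Et3N in CH2Cl2 aromatizes F11 to F12, the allyl ester of 18.
- The zerovalent palladium complex Pd(PPh3)4 with morpholine removes the allyl group and returns 18.

**Step 13.** The most likely failure is poor acceptance of the crowded lactol in the active site, insufficient or reversed enantioselection, or acylation of the slow enantiomer outrunning racemization.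

Fallback, from 23 and rejoining at 25: acylative dynamic kinetic resolution with a small chiral acyl-transfer catalyst, a reaction type known for lactols of this kind. Acetic anhydride (excess), i-Pr2NEt and a benzotetramisole-type isothiourea, in the antipode that delivers the R configuration, should give the (1R)-triacetate F13 (both phenols are acetylated as well). Lipase-mediated butanolysis under the conditions of step 14, where no enantioselection is asked of the enzyme, removes all three acetyl groups and gives 25.

**Step 14.** The most likely failure is erosion of configuration of the freed hemiacetal by ring opening while the deacylation is still running, made worse if the hindered ester is cleaved slowly.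

Fallback, from 23 and rejoining at 25: the resolution is run with an allyloxycarbonyl donor (acetone oxime O-allyl carbonate, same lipase and amine). This gives the allyl carbonate F14, which has the same spatial arrangement at C1 as 24 but the descriptor S, because the carbonate oxygen outranks the ring oxygen. Pd(PPh3)4 with dimedone in CH2Cl2 at 0 °C then cleaves the allyl–oxygen bond, carbon dioxide is lost, and 25 is released under aprotic, near-neutral conditions without any hydrolytic step.

## Further compounds

F1 | step 9 | acylketene from 16 by loss of acetone | COc1cc(C)c(C(=O)O)c(OC(C(=O)C(OC)OC)C(=O)C(C)C(=O)C=C=O)c1OCc1ccccc1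
F2 | step 9 | triketo tert-butyl ester (tert-butanol adduct of F1) | COc1cc(C)c(C(=O)O)c(OC(C(=O)C(OC)OC)C(=O)C(C)C(=O)CC(=O)OC(C)(C)C)c1OCc1ccccc1
F3 | step 9 | tert-butyl resorcylate diaryl ether acid | COc1cc(C)c(C(=O)O)c(Oc2c(O)c(C)c(O)c(C(=O)OC(C)(C)C)c2C(OC)OC)c1OCc1ccccc1
F4 | step 9 | depsidone tert-butyl ester with C11 benzyl ether | COc1cc(C)c2c(c1OCc1ccccc1)Oc1c(c(C)c(O)c(C(=O)OC(C)(C)C)c1C(OC)OC)OC2=O
F5 | step 9 | depsidone tert-butyl ester with free C11 phenol | COc1cc(C)c2c(c1O)Oc1c(c(C)c(O)c(C(=O)OC(C)(C)C)c1C(OC)OC)OC2=O
F6 | step 8 | 2,2-dimethyl-6-(3-oxobutan-2-yl)-4H-1,3-dioxin-4-one | CC(=O)C(C)C1=CC(=O)OC(C)(C)O1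
F7 | step 8 | 6-(6,6-dimethoxy-3,5-dioxohexan-2-yl)-2,2-dimethyl-4H-1,3-dioxin-4-one | COC(OC)C(=O)CC(=O)C(C)C1=CC(=O)OC(C)(C)O1
F8 | step 8 | 6-(4-diazo-6,6-dimethoxy-3,5-dioxohexan-2-yl)-2,2-dimethyl-4H-1,3-dioxin-4-one | COC(OC)C(=O)C(=[N+]=[N-])C(=O)C(C)C1=CC(=O)OC(C)(C)O1
F9 | step 8 | 3-(benzyloxy)-2-hydroxy-4-methoxy-6-methylbenzoic acid | COc1cc(C)c(C(=O)O)c(O)c1OCc1ccccc1
F10 | step 8 | allyl 3-(benzyloxy)-2-hydroxy-4-methoxy-6-methylbenzoate | COc1cc(C)c(C(=O)OCC=C)c(O)c1OCc1ccccc1
F11 | step 8 | allyl ester of 16 | COc1cc(C)c(C(=O)OCC=C)c(OC(C(=O)C(OC)OC)C(=O)C(C)C2=CC(=O)OC(C)(C)O2)c1OCc1ccccc1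
F12 | step 8 | allyl ester of 18 | COc1cc(C)c(C(=O)OCC=C)c(Oc2c(O)c(C)c3OC(C)(C)OC(=O)c3c2C(OC)OC)c1OCc1ccccc1
F13 | step 13 | (1R)-10-methoxy-5,8-dimethyl-3,7-dioxo-1,3-dihydro-7H-isobenzofuro[4,5-b][1,4]benzodioxepine-1,4,11-triyl triacetate | COc1cc(C)c2c(c1OC(C)=O)Oc1c(c(C)c(OC(C)=O)c3c1[C@H](OC(C)=O)OC3=O)OC2=O
F14 | step 14 | allyl (1S)-4,11-dihydroxy-10-methoxy-5,8-dimethyl-3,7-dioxo-1,3-dihydro-7H-isobenzofuro[4,5-b][1,4]benzodioxepin-1-yl carbonate (same spatial arrangement as 24) | COc1cc(C)c2c(c1O)Oc1c(c(C)c(O)c3c1[C@H](OC(=O)OCC=C)OC3=O)OC2=O
A1 | alternative 1 | eight-membered lactone joining ring A (acyl carbon on C11a, benzylic CH2 on C7a) to ring B | COc1cc(C)c2c(c1OC(C)C)C(=O)Oc1c(OC2)c(C)c(OC(C)C)c(C(=O)OC(C)(C)C)c1C(OC)OC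
A2 | alternative 1 | seven-membered dibenzodioxepine with a methylene in place of the ester carbonyl | COc1cc(C)c2c(c1OC(C)C)Oc1c(OC2)c(C)c(OC(C)C)c(C(=O)OC(C)(C)C)c1C(OC)OC
A3 | alternative 2 | diaryl ether with ring A carboxylic acid and ring B para-aryloxyphenol (C5a–H) | COc1cc(C)c(C(=O)O)c(Oc2cc(C)c(O)c(C(=O)OC)c2C=O)c1OCc1ccccc1
A4 | alternative 2 | spiro ketal lactone (cyclohexadienone) from dearomatization of A3 | COc1cc(C)c2c(c1OCc1ccccc1)OC1(OC2=O)C=C(C)C(=O)C(C(=O)OC)=C1C=O
A5 | alternative 2 | depsidone with formyl and methyl ester on ring B and C11 benzyl ether | COc1cc(C)c2c(c1OCc1ccccc1)Oc1c(c(C)c(O)c(C(=O)OC)c1C=O)OC2=O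
A6 | alternative 3 | ring B aryl but-2-ynoate carrying a 2-silyloxy-3-methoxycyclohexa-1,3-dien-1-yl ether | COC1=CCCC(Oc2c(OC(=O)C#CC)c(C)c(OCc3ccccc3)c(C(=O)OC(C)(C)C)c2C(OC)OC)=C1O[Si](C)(C)C(C)(C)C
A7 | alternative 3 | protected depsidone with complete rings A, B and C | COc1cc(C)c2c(c1O[Si](C)(C)C(C)(C)C)Oc1c(c(C)c(OCc3ccccc3)c(C(=O)OC(C)(C)C)c1C(OC)OC)OC2=O
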